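The 3(2H)-furanone ring is read as a masked α′-hydroxy ynone: its enol-ether double bond C2=C3 is a latent alkyne and its ketone C1 a latent aldehyde. Disconnecting the C1–C2 bond, which lies in both the furanone ring and the ten-membered carbocycle, leaves one acyclic iodoalkyne/tertiary α-hydroxy aldehyde that already holds the trans-fused methylene lactone, the (S)-2-methylbutanoate and the Z-C4=C5 alkene. A Nozaki–Hiyama–Kishi alkynylation closes the ten-membered ring at C1–C2; oxidation then lets the C10 hydroxyl add across the ring to C3 (5-endo-dig), forming the oxygen bridge. The chain comes from a boron aldol/lactonisation of an enynal with a glycidol-derived keto ester.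

Key step: step 14

Remark: compounds 1, 5 and 13 are taken as commercial. Atom labels follow germacrane numbering of the target: C1 furanone C=O, C2 furanone CH, C3 furanone C–O, C4=C5 ring alkene (methyl C15), C6 lactone O–CH, C7 ring-fusion CH, C8 acyloxy CH, C9 CH2, C10 quaternary C–O (methyl C14), C11/C12/C13 lactone C=, C=O and =CH2.

Step 1
Reactants: 1 (2Z)-3-methylpent-2-en-4-yn-1-ol
Product: 3 (2Z)-3-methyl-5-(trimethylsilyl)pent-2-en-4-yn-1-ol, via bis-silyl ether 2 (not isolated)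
Conditions: EtMgBr (2.1 equiv), THF, 0 °C to rt; Me3SiCl (2.1 equiv); then 1 M HCl (aq), rt
Reagents that add atoms: chlorotrimethylsilane C[Si](C)(C)Cl
Why: Deprotonation of O–H and C(sp)–H, silylation of both sites and selective acid cleavage of the labile O–Si bond should leave the C-silyl alkyne (alkyne protection for step 10) with the Z alkene untouched.

Step 2
Reactants: 3 (2Z)-3-methyl-5-(trimethylsilyl)pent-2-en-4-yn-1-ol
Product: 4 (2Z)-3-methyl-5-(trimethylsilyl)pent-2-en-4-ynal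
Conditions: TEMPO (10 mol %), PhI(OAc)2 (1.1 equiv), CH2Cl2, rt
Reagents that add atoms: none
Why: Oxoammonium (TEMPO) oxidation of the allylic alcohol is neutral and stops at the aldehyde, so the Z-C4=C5 alkene should not isomerise.

Step 3
Reactants: 5 (S)-2-methylglycidol
Product: 6 (2R)-2-methylpent-4-yne-1,2-diol
Conditions: LiC≡CH·H2NCH2CH2NH2 (3 equiv), DMSO, rt; then H2O
Reagents that add atoms: lithium acetylide–ethylenediamine complex [Li]C#C.NCCN
Why: SN2 opening of the epoxide at its unsubstituted CH2 leaves the C–O bond at the quaternary carbon intact, so the tertiary carbinol (later C10) keeps the chiral-pool configuration.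

Step 4
Reactants: 6 (2R)-2-methylpent-4-yne-1,2-diol
Product: 7 (4R)-2,2,4-trimethyl-4-(prop-2-yn-1-yl)-1,3-dioxolane
Conditions: Me2C(OMe)2, PPTS (cat.), CH2Cl2, rt
Reagents that add atoms: 2,2-dimethoxypropane COC(C)(C)OC
Why: Acid-catalysed transketalisation protects the C10 and C1 hydroxyls together as an acetonide.

Step 5
Reactants: 7 (4R)-2,2,4-trimethyl-4-(prop-2-yn-1-yl)-1,3-dioxolane
Product: 8 ethyl 5-[(4R)-2,2,4-trimethyl-1,3-dioxolan-4-yl]pent-3-ynoate
Conditions: N2CHCO2Et (1.2 equiv), CuI (5 mol %), MeCN, rt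
Reagents that add atoms: ethyl diazoacetate CCOC(=O)C=[N+]=[N-]
Why: Copper-catalysed coupling of a terminal alkyne with a diazoacetate (copper acetylide/carbene coupling) gives the 3-alkynoate under base-free conditions, which avoids isomerisation to the allenoate.

Step 6
Reactants: 8 ethyl 5-[(4R)-2,2,4-trimethyl-1,3-dioxolan-4-yl]pent-3-ynoate
Product: 9 ethyl 4-oxo-5-[(4R)-2,2,4-trimethyl-1,3-dioxolan-4-yl]pentanoate
Conditions: NaAuCl4·2H2O (2 mol %), EtOH/H2O 4:1, rt
Reagents that add atoms: water O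
Why: Gold-catalysed alkyne hydration assisted by the neighbouring ester carbonyl (5-endo-dig attack of the carbonyl oxygen on the distal alkyne carbon, then hydrolysis) should place the ketone at C8 and give the γ-keto ester.

Step 7
Reactants: 9 ethyl 4-oxo-5-[(4R)-2,2,4-trimethyl-1,3-dioxolan-4-yl]pentanoate; 4 (2Z)-3-methyl-5-(trimethylsilyl)pent-2-en-4-ynal
Product: 11 (4S,5R)-5-[(1Z)-2-methyl-4-(trimethylsilyl)but-1-en-3-yn-1-yl]-4-{[(4R)-2,2,4-trimethyl-1,3-dioxolan-4-yl]acetyl}oxolan-2-one, via syn-aldol hydroxy ester 10 (not isolated)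
Conditions: (−)-Ipc2BOTf, i-Pr2NEt, CH2Cl2, −78 °C; 4, −78 to −20 °C; H2O2, MeOH, pH 7 buffer, 0 °C; then PPTS (cat.), CH2Cl2, rt
Reagents that add atoms: none
Why: Boron-mediated syn-aldol reaction then lactonisation: the bulky boron triflate should enolise the less hindered CH2 (C7, not the neopentyl-type C9) to the (Z)-enolate, whose Zimmerman–Traxler chair gives the 6,7-syn adduct with Si-face attack on the aldehyde directed by the (−)-Ipc ligands (sets C6 and C7), and the γ-hydroxy ester then closes to the trans-disubstituted lactone.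

Step 8
Reactants: 11 (4S,5R)-5-[(1Z)-2-methyl-4-(trimethylsilyl)but-1-en-3-yn-1-yl]-4-{[(4R)-2,2,4-trimethyl-1,3-dioxolan-4-yl]acetyl}oxolan-2-one
Product: 12 (4R,5R)-4-{(1R)-1-hydroxy-2-[(4R)-2,2,4-trimethyl-1,3-dioxolan-4-yl]ethyl}-5-[(1Z)-2-methyl-4-(trimethylsilyl)but-1-en-3-yn-1-yl]oxolan-2-one
Conditions: LiBH(s-Bu)3 (1.1 equiv), THF, −78 °C; then AcOH
Reagents that add atoms: none
Why: Felkin–Anh-controlled reduction: the bulky hydride attacks the C8 ketone anti to the larger α-substituent (C6, which carries the ring oxygen and the enyne arm), which should give the 8R alcohol, and the ketone reacts far faster than the lactone at −78 °C.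

Step 9
Reactants: 12 (4R,5R)-4-{(1R)-1-hydroxy-2-[(4R)-2,2,4-trimethyl-1,3-dioxolan-4-yl]ethyl}-5-[(1Z)-2-methyl-4-(trimethylsilyl)but-1-en-3-yn-1-yl]oxolan-2-one; 13 (2S)-2-methylbutanoic acid
Product: 14 (1R)-1-{(2R,3R)-2-[(1Z)-2-methyl-4-(trimethylsilyl)but-1-en-3-yn-1-yl]-5-oxooxolan-3-yl}-2-[(4R)-2,2,4-trimethyl-1,3-dioxolan-4-yl]ethyl (2S)-2-methylbutanoate
Conditions: DCC (1.5 equiv), DMAP (0.3 equiv), CH2Cl2, 0 °C to rt
Reagents that add atoms: none
Why: Steglich esterification acylates the only free hydroxyl with retention at C8 and, at low temperature with catalytic DMAP, should not epimerise the α-centre of the acid.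

Step 10
Reactants: 14 (1R)-1-{(2R,3R)-2-[(1Z)-2-methyl-4-(trimethylsilyl)but-1-en-3-yn-1-yl]-5-oxooxolan-3-yl}-2-[(4R)-2,2,4-trimethyl-1,3-dioxolan-4-yl]ethyl (2S)-2-methylbutanoate
Product: 17 (1R)-1-{(2R,3R)-4-methylidene-2-[(1Z)-2-methyl-4-(trimethylsilyl)but-1-en-3-yn-1-yl]-5-oxooxolan-3-yl}-2-[(4R)-2,2,4-trimethyl-1,3-dioxolan-4-yl]ethyl (2S)-2-methylbutanoate, via Mannich base 15 (not isolated), via ammonium iodide 16 (not isolated)
Conditions: LiN(SiMe3)2 (1.05 equiv), THF, −78 °C; CH2=NMe2+ I−, −78 to 0 °C; MeI, MeOH, rt; then NaHCO3 (aq), CH2Cl2, rt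
Reagents that add atoms: Eschenmoser's salt C=[N+](C)C.[I-]; iodomethane CI (its methyl is carried only by 16 and leaves as trimethylamine)
Why: Mannich methylenation: the lactone CH2 (C11) is the most acidic C–H, its lithium enolate is aminomethylated by the iminium salt, and quaternisation followed by mild-base E1cB elimination installs the exocyclic C11=C13 alkene.

Step 11
Reactants: 17 (1R)-1-{(2R,3R)-4-methylidene-2-[(1Z)-2-methyl-4-(trimethylsilyl)but-1-en-3-yn-1-yl]-5-oxooxolan-3-yl}-2-[(4R)-2,2,4-trimethyl-1,3-dioxolan-4-yl]ethyl (2S)-2-methylbutanoate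
Product: 18 (1R)-1-{(2R,3R)-2-[(1Z)-4-iodo-2-methylbut-1-en-3-yn-1-yl]-4-methylidene-5-oxooxolan-3-yl}-2-[(4R)-2,2,4-trimethyl-1,3-dioxolan-4-yl]ethyl (2S)-2-methylbutanoate
Conditions: NIS (1.2 equiv), AgNO3 (10 mol %), DMF, rt, dark
Reagents that add atoms: N-iodosuccinimide O=C1CCC(=O)N1I
Why: Silver-catalysed iododesilylation: the silver acetylide formed from the C-silyl alkyne is iodinated by NIS, which should give the 1-iodoalkyne without touching the enoate or the acetonide.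

Step 12
Reactants: 18 (1R)-1-{(2R,3R)-2-[(1Z)-4-iodo-2-methylbut-1-en-3-yn-1-yl]-4-methylidene-5-oxooxolan-3-yl}-2-[(4R)-2,2,4-trimethyl-1,3-dioxolan-4-yl]ethyl (2S)-2-methylbutanoate
Product: 19 (1R,3R)-3,4-dihydroxy-1-{(2R,3R)-2-[(1Z)-4-iodo-2-methylbut-1-en-3-yn-1-yl]-4-methylidene-5-oxooxolan-3-yl}-3-methylbutyl (2S)-2-methylbutanoate
Conditions: AcOH/H2O/THF 3:1:1, 45 °C
Reagents that add atoms: none
Why: Aqueous acetic acid hydrolyses the acetonide to the primary/tertiary 1,2-diol, whereas the esters, the lactone and the iodoalkyne are stable to these conditions.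

Step 13
Reactants: 19 (1R,3R)-3,4-dihydroxy-1-{(2R,3R)-2-[(1Z)-4-iodo-2-methylbut-1-en-3-yn-1-yl]-4-methylidene-5-oxooxolan-3-yl}-3-methylbutyl (2S)-2-methylbutanoate
Product: 20 (1R,3R)-3-hydroxy-1-{(2R,3R)-2-[(1Z)-4-iodo-2-methylbut-1-en-3-yn-1-yl]-4-methylidene-5-oxooxolan-3-yl}-3-methyl-4-oxobutyl (2S)-2-methylbutanoate
Conditions: IBX (1.5 equiv), DMSO, rt
Reagents that add atoms: none
Why: IBX oxidises the primary alcohol to the aldehyde without cleaving the 1,2-diol, and the tertiary hydroxyl cannot be oxidised; the α-carbon is quaternary, so the aldehyde cannot epimerise.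

Step 14
Reactants: 20 (1R,3R)-3-hydroxy-1-{(2R,3R)-2-[(1Z)-4-iodo-2-methylbut-1-en-3-yn-1-yl]-4-methylidene-5-oxooxolan-3-yl}-3-methyl-4-oxobutyl (2S)-2-methylbutanoate
Product: 21 (4Z,6R,7R,8R,10R)-1,10-dihydroxy-8-[(2S)-2-methylbutanoyloxy]germacra-4,11(13)-dien-2-yn-12,6-olide (ten-membered cycloalkyne, both C1 epimers)
Conditions: CrCl2 (8 equiv), NiCl2 (2 mol %), degassed THF, rt, slow addition of 20 (final 2 mM); then H2O
Reagents that add atoms: none
Why: Nozaki–Hiyama–Kishi alkynylation: divalent chromium (with catalytic nickel) inserts reductively into the C(sp)–I bond to give an alkynyl species of trivalent chromium, which adds to the aldehyde carbon C1 and so forms the C1–C2 bond. The closest known reaction type is the CrCl2/NiCl2 closure of iodoalkyne aldehydes to strained ten-membered enediyne carbocycles. The ten-membered carbocycle closes in the 10-exo-trig mode at the carbonyl; the furanone ring is not closed here and follows in step 15 by 5-endo-dig attack of the C10 hydroxyl. The new carbinol centre C1 is not controlled and need not be, since it becomes the ketone in step 15. The step needs chemoselectivity for the aldehyde over lactone, enoate and ester, which organochromium reagents provide (they should also tolerate the free tertiary hydroxyl), and cyclisation over oligomerisation, which slow addition at high dilution and the turn elements of the chain (Z-C4=C5 alkene, trans-lactone, quaternary C10) should secure.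

Step 15
Reactants: 21 (4Z,6R,7R,8R,10R)-1,10-dihydroxy-8-[(2S)-2-methylbutanoyloxy]germacra-4,11(13)-dien-2-yn-12,6-olide
Product: 23 atripliciolide (2S)-2-methylbutanoate, [(3aR,4R,6R,10Z,11aR)-6,10-dimethyl-3-methylidene-2,7-dioxo-2,3,3a,4,5,6,7,11a-octahydro-6,9-epoxycyclodeca[b]furan-4-yl] (2S)-2-methylbutanoate, via ynone 22 (not isolated)
Conditions: IBX (2 equiv), DMSO, rt; extractive work-up; then (Ph3P)AuNTf2 (3 mol %), CH2Cl2, rt
Reagents that add atoms: none
Why: IBX oxidises the propargylic alcohol to the ynone without glycol cleavage, and gold activation of the strained ring alkyne then lets the C10 hydroxyl add transannularly to C3 (5-endo-dig cycloisomerisation), which forms the oxygen bridge and the 3(2H)-furanone with C10 unchanged.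

Compound list
1 | (2Z)-3-methylpent-2-en-4-yn-1-ol | OC/C=C(/C)C#C | starting material
2 | (2Z)-trimethyl{[3-methyl-5-(trimethylsilyl)pent-2-en-4-yn-1-yl]oxy}silane | C[Si](C)(C)OC/C=C(/C)C#C[Si](C)(C)C | intermediate
3 | (2Z)-3-methyl-5-(trimethylsilyl)pent-2-en-4-yn-1-ol | OC/C=C(/C)C#C[Si](C)(C)C | intermediate
4 | (2Z)-3-methyl-5-(trimethylsilyl)pent-2-en-4-ynal | O=C/C=C(/C)C#C[Si](C)(C)C | intermediate
5 | (S)-2-methylglycidol, [(2S)-2-methyloxiran-2-yl]methanol | OC[C@@]1(C)CO1 | starting material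
6 | (2R)-2-methylpent-4-yne-1,2-diol | OC[C@@](C)(CC#C)O | intermediate
7 | (4R)-2,2,4-trimethyl-4-(prop-2-yn-1-yl)-1,3-dioxolane | O1C(C)(C)OC[C@@]1(C)CC#C | intermediate
8 | ethyl 5-[(4R)-2,2,4-trimethyl-1,3-dioxolan-4-yl]pent-3-ynoate | O1C(C)(C)OC[C@@]1(C)CC#CCC(=O)OCC | intermediate
9 | ethyl 4-oxo-5-[(4R)-2,2,4-trimethyl-1,3-dioxolan-4-yl]pentanoate | O1C(C)(C)OC[C@@]1(C)CC(=O)CCC(=O)OCC | intermediate
10 | ethyl (3S,4R,5Z)-4-hydroxy-6-methyl-3-{[(4R)-2,2,4-trimethyl-1,3-dioxolan-4-yl]acetyl}-8-(trimethylsilyl)oct-5-en-7-ynoate | CCOC(=O)C[C@@H]([C@H](O)/C=C(/C)C#C[Si](C)(C)C)C(=O)C[C@]1(C)COC(C)(C)O1 | intermediate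
11 | (4S,5R)-5-[(1Z)-2-methyl-4-(trimethylsilyl)but-1-en-3-yn-1-yl]-4-{[(4R)-2,2,4-trimethyl-1,3-dioxolan-4-yl]acetyl}oxolan-2-one | C1C(=O)O[C@H](/C=C(/C)C#C[Si](C)(C)C)[C@H]1C(=O)C[C@]2(C)COC(C)(C)O2 | intermediate
12 | (4R,5R)-4-{(1R)-1-hydroxy-2-[(4R)-2,2,4-trimethyl-1,3-dioxolan-4-yl]ethyl}-5-[(1Z)-2-methyl-4-(trimethylsilyl)but-1-en-3-yn-1-yl]oxolan-2-one | C1C(=O)O[C@H](/C=C(/C)C#C[Si](C)(C)C)[C@H]1[C@H](O)C[C@]2(C)COC(C)(C)O2 | intermediate
13 | (2S)-2-methylbutanoic acid | OC(=O)[C@@H](C)CC | starting material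
14 | (1R)-1-{(2R,3R)-2-[(1Z)-2-methyl-4-(trimethylsilyl)but-1-en-3-yn-1-yl]-5-oxooxolan-3-yl}-2-[(4R)-2,2,4-trimethyl-1,3-dioxolan-4-yl]ethyl (2S)-2-methylbutanoate | C1C(=O)O[C@H](/C=C(/C)C#C[Si](C)(C)C)[C@H]1[C@H](OC(=O)[C@@H](C)CC)C[C@]2(C)COC(C)(C)O2 | intermediate
15 | 4-[(dimethylamino)methyl] derivative of 14 at the lactone α-carbon C11 (both C11 epimers) | CN(C)CC1C(=O)O[C@H](/C=C(/C)C#C[Si](C)(C)C)[C@H]1[C@H](OC(=O)[C@@H](C)CC)C[C@]2(C)COC(C)(C)O2 | intermediate
16 | N-methyl quaternary ammonium iodide of 15 | C[N+](C)(C)CC1C(=O)O[C@H](/C=C(/C)C#C[Si](C)(C)C)[C@H]1[C@H](OC(=O)[C@@H](C)CC)C[C@]2(C)COC(C)(C)O2.[I-] | intermediate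
17 | (1R)-1-{(2R,3R)-4-methylidene-2-[(1Z)-2-methyl-4-(trimethylsilyl)but-1-en-3-yn-1-yl]-5-oxooxolan-3-yl}-2-[(4R)-2,2,4-trimethyl-1,3-dioxolan-4-yl]ethyl (2S)-2-methylbutanoate | C=C1C(=O)O[C@H](/C=C(/C)C#C[Si](C)(C)C)[C@H]1[C@H](OC(=O)[C@@H](C)CC)C[C@]2(C)COC(C)(C)O2 | intermediate
18 | (1R)-1-{(2R,3R)-2-[(1Z)-4-iodo-2-methylbut-1-en-3-yn-1-yl]-4-methylidene-5-oxooxolan-3-yl}-2-[(4R)-2,2,4-trimethyl-1,3-dioxolan-4-yl]ethyl (2S)-2-methylbutanoate | C=C1C(=O)O[C@H](/C=C(/C)C#CI)[C@H]1[C@H](OC(=O)[C@@H](C)CC)C[C@]2(C)COC(C)(C)O2 | intermediate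
19 | (1R,3R)-3,4-dihydroxy-1-{(2R,3R)-2-[(1Z)-4-iodo-2-methylbut-1-en-3-yn-1-yl]-4-methylidene-5-oxooxolan-3-yl}-3-methylbutyl (2S)-2-methylbutanoate | C=C1C(=O)O[C@H](/C=C(/C)C#CI)[C@H]1[C@H](OC(=O)[C@@H](C)CC)C[C@@](C)(O)CO | intermediate
20 | (1R,3R)-3-hydroxy-1-{(2R,3R)-2-[(1Z)-4-iodo-2-methylbut-1-en-3-yn-1-yl]-4-methylidene-5-oxooxolan-3-yl}-3-methyl-4-oxobutyl (2S)-2-methylbutanoate | C=C1C(=O)O[C@H](/C=C(/C)C#CI)[C@H]1[C@H](OC(=O)[C@@H](C)CC)C[C@@](C)(O)C=O | intermediate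
21 | (4Z,6R,7R,8R,10R)-1,10-dihydroxy-8-[(2S)-2-methylbutanoyloxy]germacra-4,11(13)-dien-2-yn-12,6-olide (C1 epimers) | C=C1C(=O)O[C@@H]2/C=C(/C)C#CC(O)[C@](C)(O)C[C@@H](OC(=O)[C@@H](C)CC)[C@@H]12 | intermediate
22 | (4Z,6R,7R,8R,10R)-10-hydroxy-8-[(2S)-2-methylbutanoyloxy]-1-oxogermacra-4,11(13)-dien-2-yn-12,6-olide | C=C1C(=O)O[C@@H]2/C=C(/C)C#CC(=O)[C@](C)(O)C[C@@H](OC(=O)[C@@H](C)CC)[C@@H]12 | intermediate
23 | atripliciolide (2S)-2-methylbutanoate, [(3aR,4R,6R,10Z,11aR)-6,10-dimethyl-3-methylidene-2,7-dioxo-2,3,3a,4,5,6,7,11a-octahydro-6,9-epoxycyclodeca[b]furan-4-yl] (2S)-2-methylbutanoate | C=C1C(=O)O[C@@H]2/C=C(/C)C3=CC(=O)[C@@](C)(C[C@@H](OC(=O)[C@@H](C)CC)[C@@H]12)O3 | target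

Total step count: 15. Longest linear sequence: 13 steps (steps 3 to 15, from 5).

Steps most likely to fail

Step 14. Intermolecular coupling (oligomerisation) or reduction of the C–I bond to C–H may outpace ring closure, because the ten-membered enyne is strained. The fallback keeps the C1–C2 closure but replaces the reductive organochromium route by a halide-free zinc acetylide addition of the terminal alkyne under amine base. It sets out from 17: buffered desilylation (Bu4NF, AcOH, THF, 0 °C) should give the terminal alkyne acetonide F1; AcOH/H2O/THF then gives the alkyne diol F2; IBX in DMSO gives the alkyne hydroxy aldehyde F3; Zn(OTf)2 and Et3N in toluene at high dilution generate the zinc acetylide in situ, which adds to the non-enolisable aldehyde and comes back to the route at 21.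

Step 10. The lactone enolate may attack the neighbouring C8 ester carbonyl (acyl transfer to C11), or the side-chain ester may be enolised and lose its configuration. The fallback moves the methylenation ahead of the esterification. It sets out from 12: Et3SiCl and imidazole give the triethylsilyl ether F4; the same enolate/Eschenmoser's salt sequence gives the Mannich base F5 and, after MeI, the ammonium iodide F6, which eliminates with NaHCO3 to the α-methylene lactone silyl ether F7; HF·pyridine in THF/pyridine frees the α-methylene alcohol F8; Steglich esterification with 13 comes back to the route at 17.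

Step 8. Facial discrimination in hydride delivery to the C8 ketone may be too low, giving the C8 epimer. The fallback uses hydroxyl-directed reduction before lactonisation. It sets out from 10, isolated after the oxidative work-up of step 7 with the acid treatment left out: Me4NBH(OAc)3 in MeCN/AcOH at −25 °C (Evans–Saksena reduction, intramolecular hydride delivery from the C6–O–boron acetoxyborohydride) should give the 6,8-anti diol ester F9; PPTS in toluene at 50 °C then lactonises it under equilibrating conditions to the more stable trans-6,12-lactone and comes back to the route at 12.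

Further compounds
F1 | step 14 | (1R)-1-{(2R,3R)-4-methylidene-2-[(1Z)-2-methylbut-1-en-3-yn-1-yl]-5-oxooxolan-3-yl}-2-[(4R)-2,2,4-trimethyl-1,3-dioxolan-4-yl]ethyl (2S)-2-methylbutanoate | C=C1C(=O)O[C@H](/C=C(/C)C#C)[C@H]1[C@H](OC(=O)[C@@H](C)CC)C[C@]2(C)COC(C)(C)O2
F2 | step 14 | (1R,3R)-3,4-dihydroxy-3-methyl-1-{(2R,3R)-4-methylidene-2-[(1Z)-2-methylbut-1-en-3-yn-1-yl]-5-oxooxolan-3-yl}butyl (2S)-2-methylbutanoate | C=C1C(=O)O[C@H](/C=C(/C)C#C)[C@H]1[C@H](OC(=O)[C@@H](C)CC)C[C@@](C)(O)CO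
F3 | step 14 | (1R,3R)-3-hydroxy-3-methyl-1-{(2R,3R)-4-methylidene-2-[(1Z)-2-methylbut-1-en-3-yn-1-yl]-5-oxooxolan-3-yl}-4-oxobutyl (2S)-2-methylbutanoate | C=C1C(=O)O[C@H](/C=C(/C)C#C)[C@H]1[C@H](OC(=O)[C@@H](C)CC)C[C@@](C)(O)C=O
F4 | step 10 | triethylsilyl ether of 12 at the C8 hydroxyl | C1C(=O)O[C@H](/C=C(/C)C#C[Si](C)(C)C)[C@H]1[C@H](O[Si](CC)(CC)CC)C[C@]2(C)COC(C)(C)O2
F5 | step 10 | 4-[(dimethylamino)methyl] derivative of F4 at the lactone α-carbon C11 (both C11 epimers) | CN(C)CC1C(=O)O[C@H](/C=C(/C)C#C[Si](C)(C)C)[C@H]1[C@H](O[Si](CC)(CC)CC)C[C@]2(C)COC(C)(C)O2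
F6 | step 10 | N-methyl quaternary ammonium iodide of F5 | C[N+](C)(C)CC1C(=O)O[C@H](/C=C(/C)C#C[Si](C)(C)C)[C@H]1[C@H](O[Si](CC)(CC)CC)C[C@]2(C)COC(C)(C)O2.[I-]
F7 | step 10 | (4S,5R)-3-methylidene-5-[(1Z)-2-methyl-4-(trimethylsilyl)but-1-en-3-yn-1-yl]-4-{(1R)-1-(triethylsilyloxy)-2-[(4R)-2,2,4-trimethyl-1,3-dioxolan-4-yl]ethyl}oxolan-2-one | C=C1C(=O)O[C@H](/C=C(/C)C#C[Si](C)(C)C)[C@H]1[C@H](O[Si](CC)(CC)CC)C[C@]2(C)COC(C)(C)O2
F8 | step 10 | (4R,5R)-4-{(1R)-1-hydroxy-2-[(4R)-2,2,4-trimethyl-1,3-dioxolan-4-yl]ethyl}-3-methylidene-5-[(1Z)-2-methyl-4-(trimethylsilyl)but-1-en-3-yn-1-yl]oxolan-2-one | C=C1C(=O)O[C@H](/C=C(/C)C#C[Si](C)(C)C)[C@H]1[C@H](O)C[C@]2(C)COC(C)(C)O2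
F9 | step 8 | ethyl (3R,4R,5Z)-4-hydroxy-3-{(1R)-1-hydroxy-2-[(4R)-2,2,4-trimethyl-1,3-dioxolan-4-yl]ethyl}-6-methyl-8-(trimethylsilyl)oct-5-en-7-ynoate | CCOC(=O)C[C@@H]([C@H](O)/C=C(/C)C#C[Si](C)(C)C)[C@H](O)C[C@]1(C)COC(C)(C)O1
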